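**Retrosynthetic overview**
- Peperomin C is cut at the C4–CHAr2 bond (Ar = 3,4,5-trimethoxyphenyl) into a benzhydryl cation (from the benzhydryl bromide) and a C4 carbanion, i.e. the β-carbon (d3, homoenolate) of (E)-4-hydroxy-2-methylbut-2-enal made nucleophilic by a chiral N-heterocyclic carbene.
- The only ring, the γ-lactone, closes last and in the same flask: the acyl azolium left after the C–C bond formation is acylated by the γ-hydroxyl.
- C4 is set by the catalyst in the C–C bond formation; C3 is set by equilibration to the trans lactone.
- The bromide comes from the benzhydrol, which comes from an aryl Grignard reagent and 3,4,5-trimethoxybenzaldehyde; the hydroxy-enal comes from its commercial acetate.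

Assumption 1: the facial sense of the triazolium catalyst in the new key step cannot be known in advance; the (5aS,10bR) antipode is written, and if the first run gives the enantiomer of the target, the commercial (5aR,10bS) antipode is used with nothing else changed.
Assumption 2: (E)-4-acetoxy-2-methylbut-2-enal (the industrial vitamin A C5 acetate) is taken as purchased.

Step 1
Reactants: 1 5-bromo-1,2,3-trimethoxybenzene; 2 3,4,5-trimethoxybenzaldehyde
Product: 5 bis(3,4,5-trimethoxyphenyl)methanol, via aryl Grignard reagent 3 (not isolated), via magnesium alkoxide 4 (not isolated)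
Conditions: Mg, I2 (cat.), THF, reflux; then 2, 0 °C → rt; sat. aq NH4Cl
Reagents that add atoms: none
Why: Grignard formation and 1,2-addition to an aryl aldehyde is routine, and the carbinol carbon carries two identical aryl groups, so no stereocentre arises.

Step 2
Reactants: 5 bis(3,4,5-trimethoxyphenyl)methanol
Product: 6 bis(3,4,5-trimethoxyphenyl)methyl bromide
Conditions: AcBr (3 equiv), CH2Cl2, 0 °C → rt; evaporate, toluene azeotrope, use crude under argon
Reagents that add atoms: acetyl bromide CC(=O)Br
Why: Acetyl bromide acetylates the doubly benzylic alcohol and the HBr released ionises the acetate (SN1 through the aryl-stabilised benzhydryl cation) to the bromide; no stereocentre is involved.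

Step 3
Reactants: 7 (E)-4-acetoxy-2-methylbut-2-enal
Product: 8 (E)-4-hydroxy-2-methylbut-2-enal
Conditions: K2CO3 (0.2 equiv), MeOH, 0 °C, 30 min; AcOH quench, short silica plug
Reagents that add atoms: none
Why: Base-catalysed transesterification (Zemplén-type methanolysis) removes the primary allylic acetate under conditions cold and brief enough to leave the E-enal untouched; the E geometry is kept, which prevents cyclisation to the lactol.

Step 4
Reactants: 6 bis(3,4,5-trimethoxyphenyl)methyl bromide; 8 (E)-4-hydroxy-2-methylbut-2-enal
Product: 10 peperomin C, via cis lactone epimer 9 (not isolated)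
Conditions: (5aS,10bR)-2-mesityl-5a,10b-dihydro-4H,6H-indeno[2,1-b][1,2,4]triazolo[4,3-d][1,4]oxazin-2-ium chloride (15 mol %), K2CO3 (1.5 equiv), 4 Å MS, CH2Cl2, −20 °C → rt, 6 added over 6 h to 8 (1.5 equiv); then DBU (0.3 equiv), rt, 12 h
Reagents that add atoms: none
Why: Proposed new method: the chiral triazolylidene adds to the aldehyde of 8 to give the extended Breslow intermediate, whose β-carbon (C4 of the product, normally electrophilic) becomes a d3 homoenolate nucleophile; it captures the aryl-stabilised benzhydryl cation released by SN1 ionisation of 6 on the face left open by the aminoindane wall, which sets C4 as S; the enol azolium then ketonises to an acyl azolium that the γ-hydroxyl acylates in a 5-exo closure, freeing catalyst and lactone, and DBU equilibrates C3 of any cis epimer 9 to the more stable trans (3S) arrangement; the closest known reaction types are the carbene-catalysed alkylation of Breslow intermediates with diarylbromomethanes, the carbene-catalysed homoenolate 1,6-addition to p-quinone methides and the carbene-catalysed redox lactonisation of hydroxy-enals.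

**Compound list**
1 | 5-bromo-1,2,3-trimethoxybenzene | COc1cc(Br)cc(OC)c1OC | starting material
2 | 3,4,5-trimethoxybenzaldehyde | COc1cc(C=O)cc(OC)c1OC | starting material
3 | 3,4,5-trimethoxyphenylmagnesium bromide (aryl Grignard reagent) | COc1cc([Mg]Br)cc(OC)c1OC | intermediate
4 | bromomagnesium bis(3,4,5-trimethoxyphenyl)methoxide (magnesium alkoxide) | COc1cc(cc(OC)c1OC)C(O[Mg]Br)c1cc(OC)c(OC)c(OC)c1 | intermediate
5 | bis(3,4,5-trimethoxyphenyl)methanol | COc1cc(cc(OC)c1OC)C(O)c1cc(OC)c(OC)c(OC)c1 | intermediate
6 | bis(3,4,5-trimethoxyphenyl)methyl bromide | COc1cc(cc(OC)c1OC)C(Br)c1cc(OC)c(OC)c(OC)c1 | intermediate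
7 | (E)-4-acetoxy-2-methylbut-2-enal | CC(=O)OC/C=C(\C)C=O | starting material
8 | (E)-4-hydroxy-2-methylbut-2-enal | OC/C=C(\C)C=O | intermediate
9 | cis lactone epimer (3-epi-peperomin C): (3R,4S)-4-[bis(3,4,5-trimethoxyphenyl)methyl]-3-methyldihydrofuran-2(3H)-one | COc1cc(C(c2cc(OC)c(OC)c(OC)c2)[C@@H]2COC(=O)[C@@H]2C)cc(OC)c1OC | intermediate
10 | peperomin C: (3S,4S)-4-[bis(3,4,5-trimethoxyphenyl)methyl]-3-methyldihydrofuran-2(3H)-one (trans) | COc1cc(C(c2cc(OC)c(OC)c(OC)c2)[C@@H]2COC(=O)[C@H]2C)cc(OC)c1OC | target

**Step count and risks**
Total step count: 4. Longest linear sequence: 3 steps (1 → 2 → 4); step 3 is a one-step side branch.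

Most likely to fail, first: step 4. The α-branched enal may form the Breslow intermediate slowly. The free hydroxyl or the carbene itself may be benzhydrylated. Alkylation may occur at the acyl carbon instead of the β-carbon. The enal may simply undergo redox lactonisation by β-protonation. A free cation may also give only modest enantioselectivity. The fallback takes ring closure and C3 out of the key step. It sets out from 6. The same carbene-catalysed β-benzhydrylation is run with the unbranched, O-protected enal (E)-4-(tert-butyldimethylsilyloxy)but-2-enal (purchased, O=C/C=C/CO[Si](C)(C)C(C)(C)C). The acceptor for the acyl azolium is 1,1,1,3,3,3-hexafluoropropan-2-ol (3 equiv, OC(C(F)(F)F)C(F)(F)F), chosen because it is too weakly nucleophilic to intercept the benzhydryl cation as methanol would. This gives 1,1,1,3,3,3-hexafluoropropan-2-yl (3R)-3-{[(tert-butyldimethylsilyl)oxy]methyl}-4,4-bis(3,4,5-trimethoxyphenyl)butanoate F1. TsOH in MeOH removes the silyl group and the freed alcohol closes onto the active ester to give (4R)-4-[bis(3,4,5-trimethoxyphenyl)methyl]dihydrofuran-2(3H)-one F2. LDA in THF at −78 °C followed by MeI methylates the enolate anti to the C4 substituent (standard trans-selective alkylation of β-substituted butyrolactones), and the route is rejoined at 10.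

Second: step 2. The bromide is moisture-sensitive, and under HBr the electron-rich rings can be alkylated by the cation (Friedel–Crafts self-condensation). The fallback changes the electrophile class to a neutral p-quinone methide. It sets out from 3. Excess 3 (2.5 equiv; one equivalent is spent on the phenol) is added to purchased syringaldehyde (COc1cc(C=O)cc(OC)c1O) to give (4-hydroxy-3,5-dimethoxyphenyl)(3,4,5-trimethoxyphenyl)methanol F3. TMSBr in CH2Cl2 followed by a wash with aqueous NaHCO3 (net loss of water) gives 2,6-dimethoxy-4-[(3,4,5-trimethoxyphenyl)methylidene]cyclohexa-2,5-dien-1-one F4, used at once. Under the triazolium catalyst of step 4, the homoenolate of 8 adds 1,6 to F4 and the acyl azolium lactonises, followed by the same DBU equilibration. This gives (3S,4S)-4-[(4-hydroxy-3,5-dimethoxyphenyl)(3,4,5-trimethoxyphenyl)methyl]-3-methyldihydrofuran-2(3H)-one F5; it is a mixture at the diarylmethine carbon, which stops being a stereocentre in the next operation. MeI and K2CO3 in acetone methylate the phenol, and the route is rejoined at 10.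

Third: step 3. Methoxide may add to the enal or isomerise it to the Z form, which cyclises and dehydrates to 3-methylfuran; 8 is also small and water-soluble. The fallback masks the aldehyde first. It sets out from 7. HC(OMe)3 with catalytic PPTS in MeOH gives (E)-4,4-dimethoxy-3-methylbut-2-en-1-yl acetate F6. K2CO3 in MeOH then removes the acetate safely to give (E)-4,4-dimethoxy-3-methylbut-2-en-1-ol F7. Amberlyst-15 in wet acetone at 0 °C hydrolyses the acetal, and the route is rejoined at 8.

**Further compounds**
F1 | step 4 | 1,1,1,3,3,3-hexafluoropropan-2-yl (3R)-3-{[(tert-butyldimethylsilyl)oxy]methyl}-4,4-bis(3,4,5-trimethoxyphenyl)butanoate | COc1cc(C(c2cc(OC)c(OC)c(OC)c2)[C@@H](CC(=O)OC(C(F)(F)F)C(F)(F)F)CO[Si](C)(C)C(C)(C)C)cc(OC)c1OC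
F2 | step 4 | (4R)-4-[bis(3,4,5-trimethoxyphenyl)methyl]dihydrofuran-2(3H)-one | COc1cc(C(c2cc(OC)c(OC)c(OC)c2)[C@@H]2COC(=O)C2)cc(OC)c1OC
F3 | step 2 | (4-hydroxy-3,5-dimethoxyphenyl)(3,4,5-trimethoxyphenyl)methanol (racemic) | COc1cc(cc(OC)c1O)C(O)c1cc(OC)c(OC)c(OC)c1
F4 | step 2 | 2,6-dimethoxy-4-[(3,4,5-trimethoxyphenyl)methylidene]cyclohexa-2,5-dien-1-one | COC1=CC(=Cc2cc(OC)c(OC)c(OC)c2)C=C(OC)C1=O
F5 | step 2 | (3S,4S)-4-[(4-hydroxy-3,5-dimethoxyphenyl)(3,4,5-trimethoxyphenyl)methyl]-3-methyldihydrofuran-2(3H)-one (mixture at the diarylmethine carbon) | COc1cc(C(c2cc(OC)c(O)c(OC)c2)[C@@H]2COC(=O)[C@H]2C)cc(OC)c1OC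
F6 | step 3 | (E)-4,4-dimethoxy-3-methylbut-2-en-1-yl acetate | CC(=O)OC/C=C(\C)C(OC)OC
F7 | step 3 | (E)-4,4-dimethoxy-3-methylbut-2-en-1-ol | OC/C=C(\C)C(OC)OC
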